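Ring C is cut at O1–C2 and C4–C3. The feature used is that O1 and C4 sit on neighbouring carbons (C8a, C4a) of ring A while C2–C3 is a two-carbon unit bound to ring B: the pyranone can therefore be assembled from an ortho-iodophenol (ring A, prenyl already at C6), carbon monoxide (C4) and the ring B arylacetylene. One palladium-catalysed carbonylative alkynylation/6-endo cyclisation forges C4–C3 and O1–C2 and delivers the complete flavone skeleton. Its planar C2=C3 bond is then the handle for stereochemistry: ligand-controlled copper hydride 1,4-reduction sets C2, substrate-controlled enolate hydroxylation sets C3 trans, and the methoxymethyl ethers are removed last.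

Key step: step 7

Remark: the four phenols that are free in the target are carried as methoxymethyl (MOM) ethers, because this group directs the ortho-lithiation of step 2 and can be removed at the end without touching the prenyl alkene or the 3'-methyl ether.

Step 1
Reactants: 1 resorcinol
Product: 2 1,3-bis(methoxymethoxy)benzene
Conditions: MOMCl, i-Pr2NEt, CH2Cl2, 0 °C to rt
Reagents that add atoms: chloromethyl methyl ether, COCCl
Why: Double O-alkylation of the phenols (MOM protection); the acetal ethers are stable to the organolithium, palladium and copper hydride steps and serve as ortho-directing groups in step 2.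

Step 2
Reactants: 2 1,3-bis(methoxymethoxy)benzene
Product: 4 1,3-bis(methoxymethoxy)-2-(3-methylbut-2-enyl)benzene, via aryllithium 3 (not isolated)
Conditions: n-BuLi, THF, 0 °C; then CuBr·SMe2 (10 mol %), prenyl bromide, −78 °C to rt
Reagents that add atoms: prenyl bromide (1-bromo-3-methylbut-2-ene), CC(C)=CCBr
Why: Directed ortho-metalation occurs only at the carbon between the two MOM ethers, and copper-catalysed SN2 allylation of the aryllithium places the prenyl group where C6 of the flavonoid will be, flanked by the future 5- and 7-oxygens.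

Step 3
Reactants: 4 1,3-bis(methoxymethoxy)-2-(3-methylbut-2-enyl)benzene
Product: 6 3,5-bis(methoxymethoxy)-4-(3-methylbut-2-enyl)phenol, via arylboronate 5 (not isolated)
Conditions: [Ir(OMe)(cod)]2 (1.5 mol %), 4,4'-di-tert-butyl-2,2'-bipyridine (3 mol %), B2pin2, THF, 60 °C; then NaOH (aq), H2O2 (30 %), 0 °C to rt
Reagents that add atoms: hydrogen peroxide, OO
Why: Sterically controlled iridium-catalysed aromatic C–H borylation attacks the only ring C–H without an ortho substituent (para to the prenyl group), and oxidation of the C–B bond with basic hydrogen peroxide gives the phenol that becomes O1; the trisubstituted prenyl alkene is expected to be inert to both stages.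

Step 4
Reactants: 6 3,5-bis(methoxymethoxy)-4-(3-methylbut-2-enyl)phenol
Product: 7 2-iodo-3,5-bis(methoxymethoxy)-4-(3-methylbut-2-enyl)phenol
Conditions: N-iodosuccinimide (1.0 equiv), MeCN, −20 °C, dark
Reagents that add atoms: N-iodosuccinimide, O=C1CCC(=O)N1I
Why: Electrophilic aromatic iodination ortho to the free phenol; the two ortho positions are equivalent by symmetry and the para position is blocked, so a single mono-iodide should result.

Step 5
Reactants: 8 3,4-dihydroxy-5-methoxybenzaldehyde (5-hydroxyvanillin)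
Product: 9 3-methoxy-4,5-bis(methoxymethoxy)benzaldehyde
Conditions: MOMCl, i-Pr2NEt, CH2Cl2, 0 °C to rt
Reagents that add atoms: chloromethyl methyl ether, COCCl
Why: MOM protection of the ring B catechol by O-alkylation as in step 1; the aldehyde is untouched.

Step 6
Reactants: 9 3-methoxy-4,5-bis(methoxymethoxy)benzaldehyde
Product: 10 5-ethynyl-1-methoxy-2,3-bis(methoxymethoxy)benzene
Conditions: dimethyl (1-diazo-2-oxopropyl)phosphonate, K2CO3, MeOH, rt
Reagents that add atoms: dimethyl (1-diazo-2-oxopropyl)phosphonate, COP(=O)(OC)C(=[N+]=[N-])C(C)=O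
Why: Seyferth–Gilbert homologation in its Ohira–Bestmann form converts the aldehyde into the terminal alkyne under mild carbonate/methanol conditions that leave the MOM ethers intact.

Step 7
Reactants: 7 2-iodo-3,5-bis(methoxymethoxy)-4-(3-methylbut-2-enyl)phenol; 10 5-ethynyl-1-methoxy-2,3-bis(methoxymethoxy)benzene
Product: 13 2-[3-methoxy-4,5-bis(methoxymethoxy)phenyl]-5,7-bis(methoxymethoxy)-6-(3-methylbut-2-enyl)-4H-chromen-4-one, via ynone 11 (not isolated), via enaminone 12 (not isolated)
Conditions: PdCl2(dppf) (5 mol %), CO (20 bar), Et2NH, 100 °C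
Reagents that add atoms: carbon monoxide, [C-]#[O+]
Why: Zerovalent palladium, formed in situ from PdCl2(dppf), inserts into the C–I bond of 7, CO insertion gives an aroyl-palladium species, and alkynyl transfer from 10 with reductive elimination gives ynone 11 (C4–C3, together with C4a–C4); diethylamine adds to 11 to give enaminone 12, and the ortho phenol then displaces the amine at the aryl-bearing carbon (O1–C2) to give the γ-pyrone. The closest known reaction type is the palladium-catalysed carbonylative Sonogashira coupling/cyclisation of ortho-iodophenols with terminal arylacetylenes to flavones. Ring C closes in the 6-endo mode by addition–elimination at C2 of the enaminone, which cannot take the 5-exo path to an aurone. No stereocentre is created: C2 and C3 emerge sp2 and are set in steps 8 and 9. The step needs carbonylative rather than direct alkynylation (the latter would end in a 2-arylbenzofuran) and closure onto the right oxygen; CO pressure and copper-free conditions favour the former, and in 7 the only free phenol is the one ortho to iodine, all others being MOM ethers, while the acyl carbon can only join the terminal alkyne carbon.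

Step 8
Reactants: 13 2-[3-methoxy-4,5-bis(methoxymethoxy)phenyl]-5,7-bis(methoxymethoxy)-6-(3-methylbut-2-enyl)-4H-chromen-4-one
Product: 15 (2S)-2-[3-methoxy-4,5-bis(methoxymethoxy)phenyl]-5,7-bis(methoxymethoxy)-6-(3-methylbut-2-enyl)-2,3-dihydro-4H-chromen-4-one, via silyl enol ether 14 (not isolated)
Conditions: Cu(OAc)2·H2O (5 mol %), (S)-DTBM-SEGPHOS (5.5 mol %), (EtO)2MeSiH (3 equiv), toluene, 0 °C to rt; then AcOH, H2O, THF, 0 °C
Reagents that add atoms: none
Why: Asymmetric conjugate reduction (1,4-hydrosilylation) by a ligated monovalent copper hydride, a reaction type known for chromones: the chiral bisphosphine should direct hydride to the Re face of C2, which gives 2S (the antipodal ligand is used should the opposite sense be found), and the C4 oxygen is held as silyl enol ether 14, so that neither 1,2-reduction nor base-induced ring opening can follow before the mild hydrolysis.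

Step 9
Reactants: 15 (2S)-2-[3-methoxy-4,5-bis(methoxymethoxy)phenyl]-5,7-bis(methoxymethoxy)-6-(3-methylbut-2-enyl)-2,3-dihydro-4H-chromen-4-one
Product: 17 (2R,3R)-3-hydroxy-2-[3-methoxy-4,5-bis(methoxymethoxy)phenyl]-5,7-bis(methoxymethoxy)-6-(3-methylbut-2-enyl)-2,3-dihydro-4H-chromen-4-one, via sodium enolate 16 (not isolated)
Conditions: NaN(SiMe3)2 (1.1 equiv), THF, −78 °C; then 2-(phenylsulfonyl)-3-phenyloxaziridine, −78 °C; AcOH quench at −78 °C
Reagents that add atoms: 2-(phenylsulfonyl)-3-phenyloxaziridine, O=S(=O)(c1ccccc1)N1OC1c1ccccc1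
Why: Enolate α-hydroxylation with an N-sulfonyloxaziridine: C3 is the only enolisable position, and oxygen should be transferred to the enolate face anti to the pseudo-equatorial C2 aryl group, giving the 2,3-trans (2R,3R) ketol by substrate control, while the low temperature is meant to keep the enolate from opening to the chalcone, which would erase C2.

Step 10
Reactants: 17 (2R,3R)-3-hydroxy-2-[3-methoxy-4,5-bis(methoxymethoxy)phenyl]-5,7-bis(methoxymethoxy)-6-(3-methylbut-2-enyl)-2,3-dihydro-4H-chromen-4-one
Product: 18 (2R,3R)-2-(3,4-dihydroxy-5-methoxyphenyl)-3,5,7-trihydroxy-6-(3-methylbut-2-enyl)-2,3-dihydro-4H-chromen-4-one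
Conditions: HCl (3 M aq), MeOH, 45 °C, argon
Reagents that add atoms: none
Why: Acid-catalysed acetal exchange removes the four MOM groups as dimethoxymethane; C3 is not epimerised under acid, any reversible opening of ring C at C2 through the para-quinone methide of ring B should re-close to the more stable 2,3-trans isomer, and the mild temperature is chosen to avoid cyclisation of the 5- or 7-hydroxyl onto the prenyl group.

Compound list
1 | resorcinol | Oc1cccc(O)c1 | starting material
2 | 1,3-bis(methoxymethoxy)benzene | COCOc1cccc(OCOC)c1 | intermediate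
3 | 2,6-bis(methoxymethoxy)phenyllithium | [Li]c1c(OCOC)cccc1OCOC | intermediate (not isolated)
4 | 1,3-bis(methoxymethoxy)-2-(3-methylbut-2-enyl)benzene | COCOc1cccc(OCOC)c1CC=C(C)C | intermediate
5 | 2-[3,5-bis(methoxymethoxy)-4-(3-methylbut-2-enyl)phenyl]-4,4,5,5-tetramethyl-1,3,2-dioxaborolane | CC(C)=CCc1c(OCOC)cc(cc1OCOC)B1OC(C)(C)C(C)(C)O1 | intermediate (not isolated)
6 | 3,5-bis(methoxymethoxy)-4-(3-methylbut-2-enyl)phenol | CC(C)=CCc1c(OCOC)cc(O)cc1OCOC | intermediate
7 | 2-iodo-3,5-bis(methoxymethoxy)-4-(3-methylbut-2-enyl)phenol | CC(C)=CCc1c(OCOC)cc(O)c(I)c1OCOC | intermediate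
8 | 3,4-dihydroxy-5-methoxybenzaldehyde (5-hydroxyvanillin) | COc1cc(C=O)cc(O)c1O | starting material
9 | 3-methoxy-4,5-bis(methoxymethoxy)benzaldehyde | COCOc1cc(C=O)cc(OC)c1OCOC | intermediate
10 | 5-ethynyl-1-methoxy-2,3-bis(methoxymethoxy)benzene | COCOc1cc(C#C)cc(OC)c1OCOC | intermediate
11 | 1-[6-hydroxy-2,4-bis(methoxymethoxy)-3-(3-methylbut-2-enyl)phenyl]-3-[3-methoxy-4,5-bis(methoxymethoxy)phenyl]prop-2-yn-1-one | CC(C)=CCc1c(OCOC)cc(O)c(C(=O)C#Cc2cc(OC)c(OCOC)c(OCOC)c2)c1OCOC | intermediate (not isolated)
12 | 3-(diethylamino)-1-[6-hydroxy-2,4-bis(methoxymethoxy)-3-(3-methylbut-2-enyl)phenyl]-3-[3-methoxy-4,5-bis(methoxymethoxy)phenyl]prop-2-en-1-one (alkene geometry not defined) | CCN(CC)C(=CC(=O)c1c(O)cc(OCOC)c(CC=C(C)C)c1OCOC)c1cc(OC)c(OCOC)c(OCOC)c1 | intermediate (not isolated)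
13 | 2-[3-methoxy-4,5-bis(methoxymethoxy)phenyl]-5,7-bis(methoxymethoxy)-6-(3-methylbut-2-enyl)-4H-chromen-4-one | COCOc1cc2oc(-c3cc(OC)c(OCOC)c(OCOC)c3)cc(=O)c2c(OCOC)c1CC=C(C)C | intermediate
14 | (2S)-4-{[diethoxy(methyl)silyl]oxy}-2-[3-methoxy-4,5-bis(methoxymethoxy)phenyl]-5,7-bis(methoxymethoxy)-6-(3-methylbut-2-enyl)-2H-chromene | COc1cc([C@H]2Oc3cc(OCOC)c(CC=C(C)C)c(OCOC)c3C(O[Si](C)(OCC)OCC)=C2)cc(OCOC)c1OCOC | intermediate (not isolated)
15 | (2S)-2-[3-methoxy-4,5-bis(methoxymethoxy)phenyl]-5,7-bis(methoxymethoxy)-6-(3-methylbut-2-enyl)-2,3-dihydro-4H-chromen-4-one | COc1cc([C@H]2Oc3cc(OCOC)c(CC=C(C)C)c(OCOC)c3C(=O)C2)cc(OCOC)c1OCOC | intermediate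
16 | sodium (2S)-2-[3-methoxy-4,5-bis(methoxymethoxy)phenyl]-5,7-bis(methoxymethoxy)-6-(3-methylbut-2-enyl)-2H-chromen-4-olate | COc1cc([C@H]2Oc3cc(OCOC)c(CC=C(C)C)c(OCOC)c3C([O-])=C2)cc(OCOC)c1OCOC.[Na+] | intermediate (not isolated)
17 | (2R,3R)-3-hydroxy-2-[3-methoxy-4,5-bis(methoxymethoxy)phenyl]-5,7-bis(methoxymethoxy)-6-(3-methylbut-2-enyl)-2,3-dihydro-4H-chromen-4-one | COc1cc([C@H]2Oc3cc(OCOC)c(CC=C(C)C)c(OCOC)c3C(=O)[C@@H]2O)cc(OCOC)c1OCOC | intermediate
18 | (2R,3R)-2-(3,4-dihydroxy-5-methoxyphenyl)-3,5,7-trihydroxy-6-(3-methylbut-2-enyl)-2,3-dihydro-4H-chromen-4-one | COc1cc([C@H]2Oc3cc(O)c(CC=C(C)C)c(O)c3C(=O)[C@@H]2O)cc(O)c1O | target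

Total step count: 10. Longest linear sequence: 8 steps (steps 1–4 and 7–10).

Steps most likely to fail

1. Step 8. Hydride transfer to the electron-rich, doubly donor-substituted pyranone may be too slow, the facial discrimination at C2 may be insufficient, or the C4 carbonyl may be reduced as well. The fallback sets out from 7 and returns at 15; it adds ring B after ring C instead of before it. Iodophenol 7 is carbonylated under the conditions of step 7 with ethynyltrimethylsilane, which should give 5,7-bis(methoxymethoxy)-6-(3-methylbut-2-enyl)-4H-chromen-4-one F1 after amine-induced loss of the silyl group at the enaminone stage. Purchased 3-methoxycatechol F2 is converted with MOMCl/i-Pr2NEt into 1-methoxy-2,3-bis(methoxymethoxy)benzene F3. Iridium-catalysed C–H borylation ([Ir(OMe)(cod)]2, 4,4'-di-tert-butyl-2,2'-bipyridine, B2pin2) functionalises F3 at its only unhindered position and gives 2-[3-methoxy-4,5-bis(methoxymethoxy)phenyl]-4,4,5,5-tetramethyl-1,3,2-dioxaborolane F4. Rhodium-catalysed asymmetric 1,4-addition of F4 to F1 ([Rh(OH)(cod)]2, a chiral diene or an electron-poor chiral bisphosphine in the enantiomer that gives 2S, aqueous KOH, dioxane, 40 °C) then forms the C2–aryl bond and the C2 stereocentre together and gives flavanone 15.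

2. Step 9. The enolate may expel the ring oxygen, that is, open to the chalcone phenoxide and lose the C2 configuration on re-closure, or it may add to the sulfonimine that the oxidant leaves behind. The fallback sets out from silyl enol ether 14 and returns at 17; it avoids any free enolate. The solution of 14 from step 8 is not hydrolysed but treated with nitrosobenzene and catalytic Et3SiOTf in CH2Cl2 at −78 °C (O-selective nitroso aldol reaction). Attack anti to the C2 aryl group should give (2R,3R)-3-(anilinooxy)-2-[3-methoxy-4,5-bis(methoxymethoxy)phenyl]-5,7-bis(methoxymethoxy)-6-(3-methylbut-2-enyl)-2,3-dihydro-4H-chromen-4-one F5. Reductive N–O cleavage (Mo(CO)6, MeCN/H2O, 70 °C) then gives 17.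

3. Step 7. The aroyl-palladium intermediate may be captured by diethylamine to give an amide, alkynylation may outrun CO insertion, or oxidative addition into the electron-rich, doubly ortho-substituted aryl iodide may stall. The fallback sets out from phenol 6 and returns at 13; it installs the C4 carbon first and then makes the two ring C bonds one after the other. Magnesium-mediated ortho-formylation of 6 (MgCl2, Et3N, paraformaldehyde, MeCN, reflux) gives 6-hydroxy-2,4-bis(methoxymethoxy)-3-(3-methylbut-2-enyl)benzaldehyde F6. The lithium acetylide of 10 (n-BuLi, THF, −78 °C, in excess to allow for the phenol) adds to F6 and gives racemic 1-[6-hydroxy-2,4-bis(methoxymethoxy)-3-(3-methylbut-2-enyl)phenyl]-3-[3-methoxy-4,5-bis(methoxymethoxy)phenyl]prop-2-yn-1-ol F7. MnO2 in CH2Cl2 oxidises F7 to ynone 11, and diethylamine in ethanol closes ring C through enaminone 12 to flavone 13.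

Further compounds
F1 | step 8 | 5,7-bis(methoxymethoxy)-6-(3-methylbut-2-enyl)-4H-chromen-4-one | COCOc1cc2occc(=O)c2c(OCOC)c1CC=C(C)C
F2 | step 8 | 3-methoxycatechol (purchased) | COc1cccc(O)c1O
F3 | step 8 | 1-methoxy-2,3-bis(methoxymethoxy)benzene | COCOc1cccc(OC)c1OCOC
F4 | step 8 | 2-[3-methoxy-4,5-bis(methoxymethoxy)phenyl]-4,4,5,5-tetramethyl-1,3,2-dioxaborolane | COCOc1cc(cc(OC)c1OCOC)B1OC(C)(C)C(C)(C)O1
F5 | step 9 | (2R,3R)-3-(anilinooxy)-2-[3-methoxy-4,5-bis(methoxymethoxy)phenyl]-5,7-bis(methoxymethoxy)-6-(3-methylbut-2-enyl)-2,3-dihydro-4H-chromen-4-one | COc1cc([C@H]2Oc3cc(OCOC)c(CC=C(C)C)c(OCOC)c3C(=O)[C@@H]2ONc2ccccc2)cc(OCOC)c1OCOC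
F6 | step 7 | 6-hydroxy-2,4-bis(methoxymethoxy)-3-(3-methylbut-2-enyl)benzaldehyde | CC(C)=CCc1c(OCOC)cc(O)c(C=O)c1OCOC
F7 | step 7 | 1-[6-hydroxy-2,4-bis(methoxymethoxy)-3-(3-methylbut-2-enyl)phenyl]-3-[3-methoxy-4,5-bis(methoxymethoxy)phenyl]prop-2-yn-1-ol (racemic) | CC(C)=CCc1c(OCOC)cc(O)c(C(O)C#Cc2cc(OC)c(OCOC)c(OCOC)c2)c1OCOC
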